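The target is cut at both exocyclic CH2–aryl bonds at once. This leaves an enantiopure tetrahydrofuran core and two copies of one aryl bromide. The C2 axis through ring oxygen O1 and the midpoint of C3–C4 makes these two bonds equivalent, and each lies one atom outside the stereocentres C3 and C4. A single nickel-catalysed reductive coupling therefore joins two 3,4-dimethoxyphenyl rings to (3S,4S)-3,4-bis(iodomethyl)tetrahydrofuran without touching its configuration. The diiodide is made from furan-3,4-dicarboxylic acid by cis-hydrogenation, closure to the meso anhydride, desymmetrising methanolysis, epimerisation of the ester-bearing carbon, reduction and iodination. No half of the material is discarded in a resolution.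

Key step: step 7

Assumption: quinidine is taken to open anhydride 3 in the same spatial sense as it opens carbocyclic five- and six-membered meso anhydrides, giving 4 as drawn; if a configuration check on diol 6 showed the mirror image, the pseudo-enantiomeric quinine would be used and nothing else would change.

Step 1
Reactants: 1 furan-3,4-dicarboxylic acid
Product: 2 cis-tetrahydrofuran-3,4-dicarboxylic acid (meso, 3R,4S)
Conditions: H2 (50 bar), 5% Rh/C, AcOH–H2O, 60 °C
Reagents that add atoms: none
Why: Heterogeneous catalytic hydrogenation of the furan delivers all four hydrogens from the face bound to rhodium, so C3 and C4 are set cis to each other (meso), and rhodium saturates furans with little C–O hydrogenolysis while leaving the carboxylic acids untouched.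

Step 2
Reactants: 2 cis-tetrahydrofuran-3,4-dicarboxylic acid
Product: 3 cis-tetrahydro-1H,3H-furo[3,4-c]furan-1,3-dione (meso anhydride, 3aR,6aS)
Conditions: Ac2O, reflux; evaporation, recrystallisation from toluene
Reagents that add atoms: none
Why: Dehydrative cyclisation of a cis-1,2-diacid with acetic anhydride closes the five-membered anhydride, which only the cis isomer can form as a cis-fused bicyclo[3.3.0] system, so the step also secures the relative configuration.

Step 3
Reactants: 3 meso anhydride
Product: 4 (3S,4R)-4-(methoxycarbonyl)tetrahydrofuran-3-carboxylic acid (cis half-ester)
Conditions: quinidine (1.1 equiv), MeOH (3 equiv), toluene, −55 °C; then 2 M HCl wash (alkaloid recovered), EtOAc extraction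
Reagents that add atoms: methanol, SMILES CO
Why: In this cinchona-alkaloid-mediated desymmetrising alcoholysis of a meso cyclic anhydride, the quinuclidine nitrogen of quinidine acts as a general base and directs methanol to one of the two enantiotopic carbonyl groups, which fixes the absolute configuration as C3 (acid) S and C4 (ester) R.

Step 4
Reactants: 4 cis half-ester
Product: 5 (3S,4S)-4-(methoxycarbonyl)tetrahydrofuran-3-carboxylic acid (trans half-ester)
Conditions: NaOMe (3 equiv), dry MeOH, reflux; then aq HCl to pH 2, EtOAc extraction
Reagents that add atoms: none
Why: Thermodynamic base-mediated epimerisation through the ester enolate inverts only C4, because C3 sits next to a carboxylate that resists a second deprotonation, and the less crowded trans isomer should dominate at equilibrium; expulsion of O1 from the enolate would be the reverse of a 5-endo-trig closure and is stereoelectronically hindered.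

Step 5
Reactants: 5 trans half-ester
Product: 6 [(3R,4R)-tetrahydrofuran-3,4-diyl]dimethanol (C2-symmetric trans diol)
Conditions: LiAlH4 (4 equiv), THF, 0 °C to reflux; H2O/aq NaOH quench, salts washed with hot THF
Reagents that add atoms: none
Why: Exhaustive LiAlH4 reduction turns acid and ester alike into CH2OH, which makes the two arms identical and gives the C2-symmetric diol with C3 and C4 untouched (the change of descriptor to R,R reflects CIP priorities only).

Step 6
Reactants: 6 trans diol
Product: 8 (3S,4S)-3,4-bis(iodomethyl)tetrahydrofuran, via iodo alcohol 7 (not isolated)
Conditions: PPh3 (2.6 equiv), imidazole (5 equiv), I2 (2.6 equiv), THF–MeCN, 0 °C to rt, protected from light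
Reagents that add atoms: iodine, SMILES II
Why: In this Appel-type iodination (Garegg–Samuelsson conditions), iodide displaces each primary alkoxyphosphonium group by SN2 at the exocyclic carbon, and competing closure of the 1,4-diol to a second ether ring is disfavoured because that ring would be trans-fused (bicyclo[3.3.0]).

Step 7
Reactants: 8 (3S,4S)-3,4-bis(iodomethyl)tetrahydrofuran; 9 4-bromo-1,2-dimethoxybenzene (two equivalents incorporated)
Product: 11 (3S,4S)-3,4-bis(3,4-dimethoxybenzyl)tetrahydrofuran (target), via mono-arylated iodide 10 (not isolated)
Conditions: NiBr2(dme) (15 mol%), 4,4'-di-tert-butyl-2,2'-bipyridine (dtbbpy, 18 mol%), Zn dust (5 equiv), 9 (3 equiv), dry DMA, 40 °C, 8 added by syringe pump over 6 h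
Reagents that add atoms: none
Why: Zerovalent nickel bearing dtbbpy inserts into the C–Br bond of 9, the divalent arylnickel bromide captures the primary radical that monovalent nickel releases from a C–I bond of 8 by iodine abstraction, and the trivalent aryl(alkyl)nickel species reductively eliminates the CH2–aryl bond while zinc restores the low-valent catalyst; the same cycle then runs on 10. The closest known reaction type is the nickel-catalysed reductive cross-electrophile coupling of primary alkyl iodides with aryl bromides, applied here twice in one flask. No ring is closed and no stereocentre is created: each radical carbon is exocyclic, one bond away from C3 or C4, and has no heteroatom on its β-carbon, so there is no path to epimerisation or to loss of O1. The selectivity needed is cross- over homo-coupling at both arms; it comes from the two-electron activation of the C(sp2)–Br bond versus the one-electron activation of the C(sp3)–I bond, and it is reinforced by an excess of 9 and slow addition of 8 to offset the sluggish oxidative addition of the electron-rich bromide. Collapse of the 1,4-diiodide to a cyclobutane is held back because that ring would be trans-fused to the tetrahydrofuran (bicyclo[3.2.0] skeleton). A C2 rotation interchanges the two CH2I arms, so only one mono-arylated iodide 10 can form and its remaining arm reacts in the same way.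

Compound list
1 | furan-3,4-dicarboxylic acid | OC(=O)c1cocc1C(=O)O | starting material
2 | cis-tetrahydrofuran-3,4-dicarboxylic acid (meso, 3R,4S) | OC(=O)[C@H]1COC[C@H]1C(=O)O | intermediate
3 | cis-tetrahydro-1H,3H-furo[3,4-c]furan-1,3-dione (meso, 3aR,6aS) | O=C1OC(=O)[C@H]2COC[C@@H]12 | intermediate
4 | (3S,4R)-4-(methoxycarbonyl)tetrahydrofuran-3-carboxylic acid | COC(=O)[C@H]1COC[C@H]1C(=O)O | intermediate
5 | (3S,4S)-4-(methoxycarbonyl)tetrahydrofuran-3-carboxylic acid | COC(=O)[C@@H]1COC[C@H]1C(=O)O | intermediate
6 | [(3R,4R)-tetrahydrofuran-3,4-diyl]dimethanol | OC[C@@H]1COC[C@H]1CO | intermediate
7 | [(3R,4S)-4-(iodomethyl)tetrahydrofuran-3-yl]methanol (not isolated) | OC[C@@H]1COC[C@H]1CI | intermediate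
8 | (3S,4S)-3,4-bis(iodomethyl)tetrahydrofuran | IC[C@@H]1COC[C@H]1CI | intermediate
9 | 4-bromo-1,2-dimethoxybenzene | COc1ccc(Br)cc1OC | starting material
10 | (3S,4S)-3-(3,4-dimethoxybenzyl)-4-(iodomethyl)tetrahydrofuran (not isolated) | COc1ccc(C[C@@H]2COC[C@H]2CI)cc1OC | intermediate
11 | (3S,4S)-3,4-bis(3,4-dimethoxybenzyl)tetrahydrofuran | COc1ccc(C[C@@H]2COC[C@H]2Cc2ccc(OC)c(OC)c2)cc1OC | target

Total step count: 7. Longest linear sequence: 7 steps (1 to 11); 9 is bought and enters in step 7.

Steps most likely to fail

**Step 7.** Three processes could undermine the coupling.
- The electron-rich bromide adds slowly to zerovalent nickel. The iodide may therefore be consumed first by hydrodehalogenation, by alkyl–alkyl dimerisation, or by zinc insertion followed by protonation.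
- β-Hydride elimination at the alkylnickel stage toward the C3–H or C4–H bond would erase a stereocentre.
- The second radical may add to the ortho position of the aryl ring already installed, closing a six-membered ring. Ipso attack, by contrast, would only shuttle the aryl group between two equivalent arms.

The fallback separates the event into two polar operations, a Negishi coupling. From 8, zinc dust and LiCl in THF should give the bis(iodozincio) reagent F1 before any arene is present in the molecule. Pd(OAc)2/SPhos then couples both carbon–zinc bonds with 9 in THF at 50 °C, and the route is rejoined at 11.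

**Step 4.** The substrate reacts as its carboxylate, so enolisation needs excess methoxide and heat. Equilibration may stop short of the trans side, the ring may open by β-elimination of the ring alkoxide, and slow exchange at C3 would erode the enantiomeric purity. Residual cis material can only give a meso diol, which lowers throughput but not the enantiomeric purity.

The fallback moves the epimerisation to a neutral, achiral stage and introduces chirality afterwards.
- From 2, Fischer esterification (MeOH, cat. H2SO4) gives the meso dimethyl ester F2.
- Catalytic NaOMe in MeOH equilibrates it under mild conditions to the racemic trans-diester F3, with recovered cis ester recycled.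
- LiAlH4 gives the racemic trans-diol F4.
- Sequential acylation with vinyl acetate and Burkholderia cepacia lipase then parts the enantiomers as diol and diacetate, and the two successive enantioselective acylations multiply the selectivity.

The plan counts on the (3S,4S)-diol reacting faster, to give the (3R,4R)-diacetate F5 and leave 6 behind. With the opposite preference, 6 would be released from its own (3S,4S)-diacetate F6 by K2CO3/MeOH. Either way the route is rejoined at 6.

**Step 3.** Two processes would lower the enantiomeric purity: background methanolysis without the alkaloid, and weak discrimination between the enantiotopic carbonyl groups of a small, polar, oxygen-containing anhydride. Part of the water-soluble half-ester may also be lost in the acid wash.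

The fallback is a classical resolution. From 3, plain methanolysis in refluxing MeOH gives the racemic cis half-ester F7. The conditions of step 4 convert it into the racemic trans half-ester F8. Fractional crystallisation with (S)-1-phenylethylamine then separates the diastereomeric salts. The (S)-1-phenylethylammonium salt of the (3S,4S)-acid F9 is taken from the crystals, or from the mother liquor if it is the more soluble one. Acidification gives 5, where the route is rejoined.

Further compounds
F1 | step 7 | (3S,4S)-3,4-bis[(iodozincio)methyl]tetrahydrofuran | I[Zn]C[C@@H]1COC[C@H]1C[Zn]I
F2 | step 4 | dimethyl cis-tetrahydrofuran-3,4-dicarboxylate (meso, 3R,4S) | COC(=O)[C@H]1COC[C@H]1C(=O)OC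
F3 | step 4 | dimethyl trans-tetrahydrofuran-3,4-dicarboxylate, racemate (both enantiomers written) | COC(=O)[C@@H]1COC[C@H]1C(=O)OC.COC(=O)[C@H]1COC[C@@H]1C(=O)OC
F4 | step 4 | trans-tetrahydrofuran-3,4-diyldimethanol, racemate (6 and its mirror image written) | OC[C@@H]1COC[C@H]1CO.OC[C@H]1COC[C@@H]1CO
F5 | step 4 | [(3R,4R)-tetrahydrofuran-3,4-diyl]bis(methylene) diacetate (from the unwanted diol enantiomer) | CC(=O)OC[C@H]1COC[C@@H]1COC(C)=O
F6 | step 4 | [(3S,4S)-tetrahydrofuran-3,4-diyl]bis(methylene) diacetate (diacetate of 6) | CC(=O)OC[C@@H]1COC[C@H]1COC(C)=O
F7 | step 3 | cis-4-(methoxycarbonyl)tetrahydrofuran-3-carboxylic acid, racemate (4 and its mirror image written) | COC(=O)[C@H]1COC[C@H]1C(=O)O.COC(=O)[C@@H]1COC[C@@H]1C(=O)O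
F8 | step 3 | trans-4-(methoxycarbonyl)tetrahydrofuran-3-carboxylic acid, racemate (5 and its mirror image written) | COC(=O)[C@@H]1COC[C@H]1C(=O)O.COC(=O)[C@H]1COC[C@@H]1C(=O)O
F9 | step 3 | (S)-1-phenylethylammonium (3S,4S)-4-(methoxycarbonyl)tetrahydrofuran-3-carboxylate | COC(=O)[C@@H]1COC[C@H]1C(=O)[O-].C[C@H]([NH3+])c1ccccc1
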